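The runs stem from a simulated flask for an exercise; scatter was added.

The cedar run cannot have stopped for want of substrate, since 47.2% of it still stands over its last readings. Maple, with the same substrate charge and less solid reagent, rests at 86.6%, so I take the solid reagent as the limiting reagent.

| flask | substrate | solid reagent | remark | time |
|---|---|---|---|---|
| maple | 0.054 M (fed, over 3.0 h) | 0.026 M | run made earlier; the fed solution adds 0.10 times the starting volume |  |
| cedar | 0.054 M (fed, over 3.0 h) | 0.10 M | run made earlier; the fed solution adds 0.10 times the starting volume |  |
| alder | 0.027 M (fed, over 3.0 h) | 0.0513 M | run made earlier; the fed solution adds 0.10 times the starting volume |  |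
| flask | 0.054 M (fed, over 3.0 h) | 0.0513 M | the fed solution adds 0.10 times the starting volume | 2.0 d |

| run | time / d | substrate / % | first product / % | bis adduct / % |
|---|---|---|---|---|
| maple | 0.208 | 86.3 | 10.6 | 3.6 |
| maple | 0.333 | 85.9 | 9.7 | 3.9 |
| maple | 0.625 | 86.4 | 11.4 | 3.4 |
| maple | 1.25 | 86.8 | 10.6 | 3.9 |
| maple | 2.50 | 86.7 | 9.6 | 4.1 |
| cedar | 0.208 | 62.1 | 18.4 | 18.1 |
| cedar | 0.333 | 47.8 | 18.2 | 34.0 |
| cedar | 0.625 | 48.0 | 18.3 | 34.6 |
| cedar | 1.25 | 46.7 | 18.1 | 35.5 |
| cedar | 2.50 | 46.9 | 18.1 | 34.6 |
| alder | 0.500 | 63.6 | 19.0 | 17.7 |
| alder | 1.04 | 63.3 | 18.1 | 18.6 |
| alder | 1.25 | 63.2 | 18.5 | 18.6 |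
| alder | 2.08 | 63.7 | 18.7 | 18.3 |
| alder | 2.50 | 63.2 | 17.8 | 19.2 |

(each reading ± 0.5 percentage points)

- charges are per starting volume, the dose included; the dosed solution carries all of it
- given per volume of solution although it is solid: solid reagent
- at the start none of the solid reagent is in solution
- the reaction counts as stopped when no species that holds the substrate changes by six tenths of a point or more over the second half of the time

- which holds at 2.0 d: what has brought the reaction to rest, or that it has not come to rest (for what has run out or reacted, a solid counts together with what of it has only dissolved) (all of the substrate has reacted / forward and back rates have come level / it is still moving / the partner has run out first)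
- share of the substrate used up at 2.0 d
- first product at 2.0 d, in percent of the substrate charged
- bis adduct at 2.0 d, in percent of the substrate charged

Let P be first product plus 2 times bis adduct, as a share of the substrate charged. I define the capture share as P times c(substrate) over c(solid reagent), the part of the reagent charge found in products. I read it from the last 3 readings of each run. Maple gives 37.7%, cedar 47.5% and alder 29.3%. The rest of the reagent shows in neither product.

The flask's reagent charge lies between maple's and cedar's, so I first take their mean, 42.6%, which makes P 40.5%. To split P, I use a reading: with s the substrate left, first product follows half of s minus s cubed. Cedar's 47.2% gives 18.3%, and its readings average 18.2%. Then s equals 4 plus s cubed minus 2 P, all over 5. Starting from the mean of the two rests, 66.9%, this goes to 69.8%, then 70.6%.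

The weak link is the mean, for alder's share is lower and the share plainly moves. Reading it on the maple–cedar line at the flask's s gives 41.7%, and one more round gives s = 71.2%. For the flask I commit to 28.8% conversion, 17.5% first product and 11.3% bis adduct, at rest, as the cedar run was flat by 0.333 d.

The forecast says the partner has run out first, with 30% conversion, a little above mine, 17.5% first product and 12.5% bis adduct, on the ground that “the dissolved partner is also lost by a side route and runs out”.

The flask gives this: the partner has run out first, with 0% of it left, at 29.0% conversion, 17.0% first product and 12.0% bis adduct.

    solid reagent ⇌ partner, rate k1*(cs1 - [partner]) while solid is left; crystals form when [partner] > cs1 (solubility = 26.0 mM, k = 0.0170 min⁻¹)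
    substrate + partner → first product (k = 0.190 L mol⁻¹ min⁻¹)
    partner → decomposed reagent (k = 0.0100 min⁻¹)
    partner + first product → bis adduct (k = 0.560 L mol⁻¹ min⁻¹)

At 2.00 d the flask holds 0.0265 M of decomposed reagent. Its capture share comes to 43.1%, against my 41.7%. For the neighbour charged with 0.013 M of solid reagent, the line through maple and cedar, extended to its 93.6% of substrate left, gives 36.0%. That neighbour's own products make the share 30.3%.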